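- 13 min is the half-life of Z by the second step alone in delta, reckoned as if the whole charge of D stood there at once.

    J + D ⇌ D + Z (K1 = 0.72, k1 = 53 M⁻¹ s⁻¹)
    Q + D + Z → D + G (k2 = 60 M⁻² s⁻¹)
    D + G ⇌ D.G, settled at all times (K3 = 12 M⁻¹)
    D → E (k4 = 0.0011 s⁻¹)

the same everywhere: J 0.050 M; D 0.12 mM (in portions, 4); time 50 min
- delta: Q 0.120 M; the portions of D follow each other after 20 s, the first at the start
- eta: Q 0.190 M; the portions of D follow each other after 20 s, the first at the start
- zeta: Q 0.280 M; the portions of D follow each other after 20 s, the first at the start

* which of these there is most of at the end, counted by the J in it, delta (Z / G / J)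
* which of these there is most of at the end, counted by the J in it, eta (Z / G / J)
* which of these there is most of at the end, counted by the J in it, zeta (Z / G / J)
* final amount of the leader among these, as a percentage of the J charged, in delta
* final amount of the leader among these, as a percentage of the J charged, in eta
* final amount of the leader among these, as a percentage of the J charged, in zeta

- for G the D.G is counted in
- run time (delta): 50 min

- That half-life fits 3.74 times into the 50 min run, Q stands at 2.40 equivalents to J, and delta looks certain to finish. But D decays to E with a lifetime of 15.2 min, shorter than the run.
- My reckoning asks first where the flask must stop. Each D decays after a fixed mean time, so the time integral of free D, its exposure X, sums to 0.109 M·s once D is gone. Holding D as D.G delays this sum without enlarging it.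
- The rate constant of the first step, 53 M⁻¹ s⁻¹, exceeds the second step's 16.8 M⁻¹ s⁻¹ even at zeta's Q, so my reckoning holds J and Z at their balance, and Z is a share f = 41.9% of the pool J + Z.
- The pool then falls exponentially in exposure, giving G = 1 − exp(−B·Q). Here B, the life budget of the pool, is the second step's constant times f times X, 2.74 M⁻¹. This takes Q at its charge and Z at balance from the start.
- The budget gives G of 28.0% in delta, 40.6% in eta and 53.6% in zeta. The balance puts J at 41.8%, 34.5% and 27.0%. My leader is therefore J in delta, but G in eta and zeta.
- The forecast differs from this at eta. It names J at 45.5% in delta, J at 40% in eta and G at 43% in zeta, saying “J stays ahead in delta and eta but G overtakes it in zeta”.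
- The simulation gives J at 45.6% in delta, J at 39.9% in eta and G at 44.5% in zeta, the leaders the forecast named. Eta holds G at 33.7%, below my figure. Delta ends with 90.3% of its Q free, and after 500 min its J still stands at 44.9%.
- Delta's G implies an exponent that is 0.807 of B·Q, a reading. A neighbour of delta, charged with more D and otherwise alike, loses the leader that delta has. B scales with the charge of D, so this neighbour, with 3.0 × 10⁻⁴ M of D, has an exponent of 0.822, or 0.663 after that reading, and G comes to 48.5%. The neighbour ends with G in the lead at 47.3%, and J at 31.2%.

Its constants were set for the occasion, and the outcome is calculated.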